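The route is cut at C18=C19. This bond is the exocyclic alkene of the γ-alkylidene butenolide (ring E: O1, C19, C17, C21, C20) and also an endocyclic bond of seven-membered ring D. Because of this double role, one silylative vinylogous aldol condensation joins the γ-carbon C19 of a simple 4-substituted butenolide to a C18 aldehyde, closes ring D and reveals the dienyl lactone in a single flask. The precursor is the trans-anti-trans A/B/C tricycle. It bears an equatorial formyl group on C13 and, on the adjacent equatorial position of C14, a CH2–CH(OTBS)–butenolide arm. It comes from (−)-sclareol through cationic cyclisation of an allyl sulfone, whose carbanion later picks up a 3-furoyl unit.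

Key step: step 14

Remark: C1–C15 keep their labdane numbers, C18 is the carbon on C13, C16 and C17 continue the arm on C14, and ring E is O1–C19–C17–C21–C20; 12, 16, 17 and 22 are taken as epimer mixtures at centres that later steps erase.

Step 1
Reactants: 1 (−)-sclareol
Product: 2 sclareol diacetate
Conditions: AcCl (4 equiv), PhNMe2 (5 equiv), CH2Cl2, 0 °C → rt
Reagents that add atoms: acetyl chloride, CC(=O)Cl
Why: Plain O-acylation of both tertiary alcohols, in which the weakly basic aniline only scavenges HCl, so that neither ionisation of the allylic C13–O bond nor elimination at C8 should intervene and no stereocentre is touched.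

Step 2
Reactants: 2 sclareol diacetate
Product: 3 (13E)-8α-acetoxy-15-(phenylsulfonyl)labd-13-ene
Conditions: PhSO2Na (1.5 equiv), Pd(PPh3)4 (5 mol %), THF/MeOH, 40 °C; crystallisation
Reagents that add atoms: sodium benzenesulfinate, [Na+].[O-]S(=O)c1ccccc1
Why: Tsuji–Trost allylic substitution, in which zerovalent palladium ionises only the allylic C13 acetate and the soft sulfinate attacks the unsubstituted C15 end of the π-allyl complex; since allyl sulfones re-ionise under the same catalyst, the product should settle as the linear sulfone with the (13E) isomer expected to prevail, and the (13Z) isomer left in the mother liquor can be resubmitted.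

Step 3
Reactants: 3 (13E)-8α-acetoxy-15-(phenylsulfonyl)labd-13-ene
Product: 4 Δ12 tricyclic sulfone
Conditions: FSO3H (5 equiv), 2-nitropropane, −78 °C; Et3N quench
Reagents that add atoms: none
Why: Superacid-induced cation–olefin cyclisation (6-endo closure of ring C): loss of acetic acid gives the tertiary C8 cation, C14 of the (13E)-alkene bonds to its α-face through a chair that keeps the C8 methyl axial (β) and trans to 9α-H, the E geometry places C15 equatorial (14α-H), and the C13 cation loses a C12 proton to give the endocyclic alkene, while the sulfone is too weakly basic to interfere.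

Step 4
Reactants: 4 Δ12 tricyclic sulfone
Product: 6 Δ12 enal sulfone, via C18 allylic alcohol 5 (not isolated)
Conditions: SeO2 (1.5 equiv), 1,4-dioxane, 80 °C
Reagents that add atoms: selenium dioxide, O=[Se]=O
Why: Riley allylic oxidation (ene reaction, then [2,3]-shift), in which selenium binds the less substituted C12 and oxygen is delivered to the C13 methyl group (trans to C11) rather than to the hindered tertiary C14–H, and alcohol 5 is oxidised on to the enal under the same conditions.

Step 5
Reactants: 6 Δ12 enal sulfone
Product: 8 equatorial C13 aldehyde sulfone (13β-H), via axial aldehyde 7 (not isolated)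
Conditions: H2 (1 atm), Pd/C, EtOAc, rt; filter; K2CO3, MeOH, rt
Reagents that add atoms: none
Why: Heterogeneous hydrogenation of the enal C=C from the open α-face (the β-face is screened by the axial C8 methyl) should give axial aldehyde 7, and base-mediated epimerisation through the enolate then relieves the syn-axial clash with that methyl, so that C13 ends with the equatorial formyl group trans to C15.

Step 6
Reactants: 8 equatorial C13 aldehyde sulfone
Product: 9 C18 dimethyl acetal sulfone
Conditions: HC(OMe)3, p-TsOH·H2O (cat.), MeOH, rt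
Reagents that add atoms: trimethyl orthoformate, COC(OC)OC
Why: Acid-catalysed acetalisation with the orthoformate as water scavenger masks C18 against the organolithium, SmI2, borane and borohydride steps ahead, and C13 is already the stable epimer and cannot drift.

Step 7
Reactants: 9 C18 dimethyl acetal sulfone; 10 methyl furan-3-carboxylate
Product: 12 β-keto sulfone (C15 epimers), via dilithio sulfone 11 (not isolated)
Conditions: 9, n-BuLi (2.1 equiv), THF, −78 → −20 °C; 10, −78 → 0 °C; aq NH4Cl
Reagents that add atoms: none
Why: Claisen-type C-acylation of an α-sulfonyl carbanion forms C15–C16; the geminal dianion carries the second basic site that takes up the acidic proton of the product, so the reaction stops at the enolate of 12, and the new C15 centre is erased in step 8.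

Step 8
Reactants: 12 β-keto sulfone
Product: 13 3-furyl ketone
Conditions: SmI2 (2.5 equiv), THF/MeOH, −78 °C
Reagents that add atoms: none
Why: Reductive desulfonylation of a β-keto sulfone by single-electron transfer (ketyl formation, loss of sulfinate, protonation of the samarium enolate by MeOH), which at −78 °C is much faster than further reduction of the ketone and leaves acetal and furan alone.

Step 9
Reactants: 13 3-furyl ketone
Product: 14 (16R)-3-furyl carbinol
Conditions: (S)-1-methyl-3,3-diphenyltetrahydro-1H,3H-pyrrolo[1,2-c][1,3,2]oxazaborole ((S)-Me-CBS, 0.2 equiv), BH3·SMe2 (1 equiv), THF, −30 °C; MeOH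
Reagents that add atoms: none
Why: Corey–Bakshi–Shibata reduction, in which the ketone binds to the catalyst boron anti to the aryl-type 3-furyl group and hydride reaches the Si face of C16, so that the (S)-catalyst should give the (16R) alcohol in the same sense as acetophenone gives (R)-1-phenylethanol.

Step 10
Reactants: 14 (16R)-3-furyl carbinol
Product: 15 (16R)-TBS ether
Conditions: TBSCl, imidazole, DMF, rt
Reagents that add atoms: tert-butyldimethylsilyl chloride, CC(C)(C)[Si](C)(C)Cl
Why: Imidazole-promoted O-silylation with retention at C16, chosen over a silyl triflate/lutidine pair because silyl triflates attack dimethyl acetals.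

Step 11
Reactants: 15 (16R)-TBS ether
Product: 17 γ-hydroxybutenolide (C19 epimers), via furan endoperoxide 16 (not isolated)
Conditions: O2, visible light, 5,10,15,20-tetraphenylporphyrin (1 mol %), i-Pr2NEt (5 equiv), CH2Cl2, −78 °C → rt
Reagents that add atoms: oxygen, O=O
Why: [4+2] cycloaddition of singlet oxygen to the furan followed by Kornblum–DeLaMare fragmentation of 16, in which the hindered amine removes the bridgehead proton at C20, remote from the bulky C17 substituent, so that C20 becomes the lactone carbonyl and C19 the lactol carbon; no other oxidisable π-bond is left in 15.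

Step 12
Reactants: 17 γ-hydroxybutenolide
Product: 19 butenolide acetal, via ring-opened hydroxy acid 18 (not isolated)
Conditions: NaBH4, EtOH, 0 °C; then 1 M HCl to pH 3, 0 °C
Reagents that add atoms: none
Why: Borohydride reduces the ring-opened formyl tautomer of the lactol at C19 while the carboxylate is inert, and hydroxy acid 18, whose CH2OH and CO2H groups are cis, lactonises on acidification to the 4-substituted butenolide with C19 as CH2.

Step 13
Reactants: 19 butenolide acetal
Product: 20 C13 aldehyde with the (16R)-silyloxy butenolide arm on C14 (key-step precursor)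
Conditions: PPTS (0.2 equiv), acetone/H2O 10:1, 40 °C
Reagents that add atoms: water, O
Why: Mild acid hydrolysis of the dimethyl acetal, under which a hindered secondary TBS ether and the butenolide are stable and the equatorial C13 configuration cannot change for the worse.

Step 14
Reactants: 20 C13 aldehyde with the (16R)-silyloxy butenolide arm on C14
Product: 23 pentacyclic (16R)-TBS ether, via 2-silyloxyfuran aldehyde 21 (not isolated), via silylated aldol 22 (not isolated)
Conditions: TBSOTf (3 equiv), i-Pr2NEt (4 equiv), CH2Cl2 (5 mM), −40 → 0 °C; then DBU (5 equiv), 0 °C → rt, same flask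
Reagents that add atoms: none
Why: O-Silylation of the lactone carbonyl and removal of a C19 proton by the hindered amine convert the butenolide into 2-silyloxyfuran 21, whose C19 adds to the TBSOTf-activated C18 aldehyde to give silylated aldol 22, and DBU then takes the remaining acidic C19–H and expels silanolate from C18 (E1cB) to create C18=C19. The closest known chemistry is the one-pot silyl triflate/amine vinylogous Mukaiyama aldol addition with DBU elimination that turns 4-substituted butenolides and aldehydes into γ-alkylidene butenolides, together with the silylative cycloaldolisation of lactone aldehydes. Ring D closes in a 7-exo-trig mode at the carbonyl carbon (enol-endo with respect to the furan C17=C19 bond), helped by the gauche arrangement of the two trans-diequatorial arms on C13 and C14. No stereocentre is left by the step: the C18 and C19 centres of 22 are erased, the alkene geometry (C13 cis to C17) is dictated by the seven-membered ring, and C14 and C16 are untouched while C13 is already the stable equatorial epimer. The step needs attack through C19 (γ) rather than C21 (α), although either would give a seven-membered ring, and the silyloxyfuran secures this because it meets activated carbonyl groups at its 5-position and so regains the conjugated lactone. It also needs enolisation of the lactone rather than of the aldehyde, which the gain in aromaticity and the shielding of the axial C13–H by the syn-axial C8 methyl should secure, while high dilution suppresses intermolecular aldol reaction and a short DBU contact protects the C16–H and C13–H positions.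

Step 15
Reactants: 23 pentacyclic (16R)-TBS ether
Product: 24 (16R)-alcohol (deacetyl target)
Conditions: HF·pyridine, THF, 0 °C → rt
Reagents that add atoms: none
Why: Fluoride-driven desilylation in a weakly acidic medium avoids the basic fluoride sources that could open or isomerise the dienyl lactone, and only the Si–O bond breaks, so C16 is retained.

Step 16
Reactants: 24 (16R)-alcohol
Product: 25 target CNP0193439.1
Conditions: Ac2O, pyridine, DMAP (cat.), CH2Cl2, 0 °C → rt
Reagents that add atoms: acetic anhydride, CC(=O)OC(C)=O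
Why: DMAP-catalysed acyl transfer to the secondary allylic alcohol proceeds at oxygen with retention at C16 and under conditions too mild to touch the alkylidene butenolide.

Compound list
1 | (−)-sclareol, (13R)-labd-14-ene-8α,13-diol | C=C[C@](C)(O)CC[C@H]2[C@](C)(O)CC[C@H]1C(C)(C)CCC[C@]21C | starting material
2 | sclareol diacetate, (13R)-8α,13-diacetoxylabd-14-ene | C=C[C@](C)(OC(C)=O)CC[C@H]2[C@](C)(OC(C)=O)CC[C@H]1C(C)(C)CCC[C@]21C | intermediate
3 | (13E)-8α-acetoxy-15-(phenylsulfonyl)labd-13-ene | O=S(=O)(c1ccccc1)C/C=C(\C)CC[C@H]2[C@](C)(OC(C)=O)CC[C@H]1C(C)(C)CCC[C@]21C | intermediate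
4 | Δ12 tricyclic sulfone: trans-anti-trans A/B/C core (5α-H, 9α-H, 8β-Me, 10β-Me, 14α-H), C12=C13 with methyl C18 on C13, β-CH2SO2Ph (C15) on C14 | O=S(=O)(c1ccccc1)C[C@@H]2C(C)=CC[C@H]1[C@@]2(C)CC[C@H]2C(C)(C)CCC[C@]12C | intermediate
5 | C18 allylic alcohol of 4 (C13–CH2OH) | O=S(=O)(c1ccccc1)C[C@@H]2C(CO)=CC[C@H]1[C@@]2(C)CC[C@H]2C(C)(C)CCC[C@]12C | intermediate
6 | Δ12 enal sulfone (C13–CHO) | O=S(=O)(c1ccccc1)C[C@@H]2C(C=O)=CC[C@H]1[C@@]2(C)CC[C@H]2C(C)(C)CCC[C@]12C | intermediate
7 | saturated axial aldehyde sulfone (13α-H, β-CHO) | O=S(=O)(c1ccccc1)C[C@@H]2[C@H](C=O)CC[C@H]1[C@@]2(C)CC[C@H]2C(C)(C)CCC[C@]12C | intermediate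
8 | saturated equatorial aldehyde sulfone (13β-H, α-CHO, trans-diequatorial to C15) | O=S(=O)(c1ccccc1)C[C@@H]2[C@@H](C=O)CC[C@H]1[C@@]2(C)CC[C@H]2C(C)(C)CCC[C@]12C | intermediate
9 | C18 dimethyl acetal of 8 | O=S(=O)(c1ccccc1)C[C@@H]2[C@@H](C(OC)OC)CC[C@H]1[C@@]2(C)CC[C@H]2C(C)(C)CCC[C@]12C | intermediate
10 | methyl furan-3-carboxylate | COC(=O)c1ccoc1 | starting material
11 | C15 α,α-dilithio derivative of 9 | [Li]C([Li])(S(=O)(=O)c1ccccc1)[C@@H]2[C@@H](C(OC)OC)CC[C@H]1[C@@]2(C)CC[C@H]2C(C)(C)CCC[C@]12C | intermediate
12 | β-keto sulfone, C15(SO2Ph)–C16(=O)–3-furyl, C15 epimers | O=C(c1ccoc1)C(S(=O)(=O)c1ccccc1)[C@@H]2[C@@H](C(OC)OC)CC[C@H]1[C@@]2(C)CC[C@H]2C(C)(C)CCC[C@]12C | intermediate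
13 | 3-furyl ketone, C15H2–C16(=O)–3-furyl | O=C(c1ccoc1)C[C@@H]2[C@@H](C(OC)OC)CC[C@H]1[C@@]2(C)CC[C@H]2C(C)(C)CCC[C@]12C | intermediate
14 | (16R)-3-furyl carbinol | O[C@@H](c1ccoc1)C[C@@H]2[C@@H](C(OC)OC)CC[C@H]1[C@@]2(C)CC[C@H]2C(C)(C)CCC[C@]12C | intermediate
15 | (16R)-TBS ether of 14 | CC(C)(C)[Si](C)(C)O[C@@H](c1ccoc1)C[C@@H]2[C@@H](C(OC)OC)CC[C@H]1[C@@]2(C)CC[C@H]2C(C)(C)CCC[C@]12C | intermediate
16 | furan endoperoxide of 15 (2,3,7-trioxabicyclo[2.2.1]hept-5-ene) | CC(C)(C)[Si](C)(C)O[C@@H](C1=CC3OOC1O3)C[C@@H]2[C@@H](C(OC)OC)CC[C@H]1[C@@]2(C)CC[C@H]2C(C)(C)CCC[C@]12C | intermediate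
17 | 4-substituted 5-hydroxy-2(5H)-furanone, C19 lactol epimers | CC(C)(C)[Si](C)(C)O[C@@H](C1=CC(=O)OC1O)C[C@@H]2[C@@H](C(OC)OC)CC[C@H]1[C@@]2(C)CC[C@H]2C(C)(C)CCC[C@]12C | intermediate
18 | ring-opened hydroxy acid, C19H2OH cis to C20O2H across C17=C21 | CC(C)(C)[Si](C)(C)O[C@@H](/C(CO)=C/C(=O)O)C[C@@H]2[C@@H](C(OC)OC)CC[C@H]1[C@@]2(C)CC[C@H]2C(C)(C)CCC[C@]12C | intermediate
19 | 4-substituted 2(5H)-furanone with C18 dimethyl acetal | CC(C)(C)[Si](C)(C)O[C@@H](C1=CC(=O)OC1)C[C@@H]2[C@@H](C(OC)OC)CC[C@H]1[C@@]2(C)CC[C@H]2C(C)(C)CCC[C@]12C | intermediate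
20 | key-step precursor: equatorial C13 aldehyde, (16R)-OTBS 4-substituted butenolide arm on C14 | CC(C)(C)[Si](C)(C)O[C@@H](C1=CC(=O)OC1)C[C@@H]2[C@@H](C=O)CC[C@H]1[C@@]2(C)CC[C@H]2C(C)(C)CCC[C@]12C | intermediate
21 | 2-(tert-butyldimethylsilyloxy)furan aldehyde | CC(C)(C)[Si](C)(C)O[C@@H](c1coc(O[Si](C)(C)C(C)(C)C)c1)C[C@@H]2[C@@H](C=O)CC[C@H]1[C@@]2(C)CC[C@H]2C(C)(C)CCC[C@]12C | intermediate
22 | ring-D-closed aldol, C18–OTBS and C19–H, epimers | CC(C)(C)[Si](C)(C)O[C@@H]1C[C@@H]2[C@@H](C(O[Si](C)(C)C(C)(C)C)C3OC(=O)C=C31)CC[C@H]1[C@@]2(C)CC[C@H]2C(C)(C)CCC[C@]12C | intermediate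
23 | pentacyclic γ-alkylidene butenolide, (16R)-OTBS (key-step product) | CC(C)(C)[Si](C)(C)O[C@@H]1C[C@@H]2[C@@H](C=C3OC(=O)C=C31)CC[C@H]1[C@@]2(C)CC[C@H]2C(C)(C)CCC[C@]12C | intermediate
24 | (16R)-alcohol, deacetyl target | O[C@@H]1C[C@@H]2[C@@H](C=C3OC(=O)C=C31)CC[C@H]1[C@@]2(C)CC[C@H]2C(C)(C)CCC[C@]12C | intermediate
25 | CNP0193439.1, (16R)-acetate | CC(=O)O[C@@H]1C[C@@H]2[C@@H](C=C3OC(=O)C=C31)CC[C@H]1[C@@]2(C)CC[C@H]2C(C)(C)CCC[C@]12C | target

Total step count: 16. Longest linear sequence: 16 steps (1 → 25); 10 is used as purchased.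

Steps most likely to fail

1. Step 14. The amine/silyl triflate pair may silylate the aldehyde as its enol ether before ring closure. The nucleophile may also react through C21, or closure of the seven-membered ring may lose out to intermolecular aldol reaction. The fallback makes the same C18=C19 bond by an intramolecular Wittig olefination; it sets out from 17 and comes back at 23. PPTS in wet acetone frees the aldehyde and gives the lactol aldehyde F1. Ph3P·HBr in MeCN exchanges the C19 lactol hydroxyl for phosphorus by way of the acyloxycarbenium ion and gives the C19 phosphonium bromide F2. Et3N in dilute CH2Cl2 then forms the stabilised ylide, which olefinates the C18 aldehyde to give 23. Bond formation is thereby tied to the phosphorus-bearing C19, and no silylating agent meets the aldehyde.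

2. Step 3. The allylic sulfone lowers the nucleophilicity of the C13=C14 alkene. Proton loss from the C8 cation, ionisation of the allyl sulfone or unselective final deprotonation may therefore outrun clean ring closure. The fallback closes ring C first and brings in sulfur afterwards; it sets out from 2 and comes back at 4.
- PdCl2(MeCN)2 (divalent palladium, [3,3] allylic acetate transposition) in THF gives (13E)-8α,15-diacetoxylabd-13-ene F3.
- FSO3H in 2-nitropropane at −78 °C cyclises this terpenyl acetate to the Δ12 tricyclic C15 acetate F4.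
- K2CO3 in MeOH gives the Δ12 tricyclic C15 alcohol F5.
- PhSSPh and n-Bu3P (Hata thioetherification, warm THF) give the C15 phenyl sulfide F6.
- H2O2 with (NH4)6Mo7O24 (cat.) in EtOH at 0 °C oxidises sulfur without touching the hindered alkene and gives 4.

3. Step 7. C15 sits on C14 between the quaternary C8 and the acetal-bearing C13. C-acylation may therefore be slow, and proton transfer or addition of unreacted butyllithium to the ester may take over. The fallback replaces the acylation by addition to a more reactive aldehyde followed by oxidation; it sets out from 9 and comes back at 12. Compound 9 is deprotonated with one equivalent of n-BuLi (THF, −78 °C) and added to furan-3-carbaldehyde (O=Cc1ccoc1) to give the β-hydroxy sulfone F7 as an epimer mixture. Dess–Martin periodinane in CH2Cl2 then oxidises it to 12.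

Further compounds
F1 | step 14 | lactol aldehyde (5-hydroxybutenolide arm, free C13 aldehyde, 16R-OTBS) | CC(C)(C)[Si](C)(C)O[C@@H](C1=CC(=O)OC1O)C[C@@H]2[C@@H](C=O)CC[C@H]1[C@@]2(C)CC[C@H]2C(C)(C)CCC[C@]12C
F2 | step 14 | C19 triphenylphosphonium bromide of the butenolide aldehyde | CC(C)(C)[Si](C)(C)O[C@@H](C1=CC(=O)OC1[P+](c1ccccc1)(c1ccccc1)c1ccccc1)C[C@@H]2[C@@H](C=O)CC[C@H]1[C@@]2(C)CC[C@H]2C(C)(C)CCC[C@]12C.[Br-]
F3 | step 3 | (13E)-8α,15-diacetoxylabd-13-ene | CC(=O)OC/C=C(\C)CC[C@H]2[C@](C)(OC(C)=O)CC[C@H]1C(C)(C)CCC[C@]21C
F4 | step 3 | Δ12 tricyclic C15 acetate | CC(=O)OC[C@@H]2C(C)=CC[C@H]1[C@@]2(C)CC[C@H]2C(C)(C)CCC[C@]12C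
F5 | step 3 | Δ12 tricyclic C15 alcohol | OC[C@@H]2C(C)=CC[C@H]1[C@@]2(C)CC[C@H]2C(C)(C)CCC[C@]12C
F6 | step 3 | Δ12 tricyclic C15 phenyl sulfide | c1ccccc1SC[C@@H]2C(C)=CC[C@H]1[C@@]2(C)CC[C@H]2C(C)(C)CCC[C@]12C
F7 | step 7 | β-hydroxy sulfone, C15(SO2Ph)–C16H(OH)–3-furyl, epimers | OC(c1ccoc1)C(S(=O)(=O)c1ccccc1)[C@@H]2[C@@H](C(OC)OC)CC[C@H]1[C@@]2(C)CC[C@H]2C(C)(C)CCC[C@]12C
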